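Two questions stand, and one quotient answers both.

* the largest share of what was charged as solid substrate, at 25 h belongs to (starting material / target / cross product)
* the largest share itself, whichever of these holds it, in percent of the solid substrate charged

| setting | green | violet | flask |
|---|---|---|---|
| solid substrate | 5.5 mM | 8.2 mM | 11 mM |
| reagent | 1.2 equiv | 1.2 equiv | 1.20 equiv |
| second substrate | 0.50 equiv | 0.50 equiv | 0.500 equiv |
| remark | run made earlier | run made earlier |  |
| time |  |  | 25 h |

| run | time / h | cross product / % | target / % | starting material / % | solid substrate / % |
|---|---|---|---|---|---|
| green | 1.33 | 7.6 | 6.9 | 85.5 | 0.4 |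
| green | 3.00 | 14.6 | 6.5 | 75.3 | 0 |
| green | 6.00 | 18.1 | 12.1 | 72.2 | 1.0 |
| green | 15.0 | 18.5 | 11.8 | 69.7 | 0 |
| violet | 2.00 | 12.1 | 9.0 | 79.9 | 0 |
| violet | 5.00 | 16.3 | 13.3 | 69.7 | 1.3 |
| violet | 10.0 | 15.4 | 15.4 | 67.6 | 0.1 |
| violet | 15.0 | 17.8 | 16.3 | 67.6 | 0 |

(each reading ± 1 percentage point)

- solid, in amounts per volume of the solution: solid substrate
- at the start none of the solid substrate is in solution
- starting material means what is dissolved; the solid is not counted in it

In the green and violet runs the shares have levelled by the last reading, so we read that level as a balance of starting material and reagent with target. Its quotient is K = p/(a·b), where p, a and x are target, starting material and cross product as fractions of the charge, and b is free reagent.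

The smaller charge, second substrate, sets the reagent balance. Cross product holds x of it, and the remainder is unaccounted for, so there are two extreme flasks:

remainder took no reagent: violet K = 28.4 M⁻¹

remainder took one reagent each: violet K = 41.1 M⁻¹, green K = 40.1 M⁻¹

We carry the second, the paid-for quotient K, the equilibrium constant of the step. We take the flask with its solid dissolved and x as in violet, and solve a = 1 − x − p:

first extreme: p = 19.6 %

second extreme: p = 19.4 %

These two differ only in the reagent balance and both borrow violet's x, so they are no bounds on the flask. On that borrowed x, we expect starting material to lead at about 62.8 %.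

The forecast gives starting material at 64.5 %, “assuming the solid still dissolves”, a little above our figure.

The flask gives starting material at 67.4 %, target 19.1 %, cross product 13.5 %. That cross product is less than the 17.8 % we borrowed, and our figure for starting material lies 4.6 percentage points low.

    second substrate + reagent → second product (k = 73.0 M⁻¹ h⁻¹)
    solid substrate ⇌ starting material, rate k2*(cs2 - [starting material]) while solid is left; crystals form when [starting material] > cs2 (solubility = 8.70 mM, k = 2.00 h⁻¹)
    starting material + reagent ⇌ target (K = 40.0 M⁻¹, k = 10.0 M⁻¹ h⁻¹)
    starting material + second substrate → cross product (k = 54.0 M⁻¹ h⁻¹)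

In the flask the step between starting material, reagent and target relaxes with a half-life of 1.75 h, short against the 25 h asked. Second substrate stands at 0 % by then, and the flask's quotient, with reagent at 53.7 % of its charge, is 40.0 M⁻¹, where the violet reading gave 41.1 M⁻¹. The neighbouring flask with 4.80 equiv of reagent ends with target at 60.8 %, starting material at 37.2 % and reagent at 77.3 % of its charge, a quotient of 40.0 M⁻¹.

Readings and results are simulated on assumed constants, and the scatter is random.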